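Ring B of this ent-labdane (C5–C10) is cut at C6–C7 and C5–C10. Its C8 methylidene is a latent ketone and the quaternary C4 can be grown from a ketone, so ring B is read as the [4+2] adduct of a 2-silyloxy diene (C7=C8–C9=C10) and a vinyl ketone (C5=C6 on C4=O) joined by the C1–C3 chain. One catalytic enantioselective intramolecular Diels–Alder reaction of an acyclic trienone thus closes rings A and B together and creates the quaternary C10; C5, C9 and C4 are then relayed from C10 by equilibration and substrate control. The myrcene-type side chain is in place beforehand; the Z-coumarate is added last.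

Key step: step 7

Remark: atom numbers (C1–C20) are labdane numbers throughout.
Remark: acid 21 is taken as a catalogue reagent.
Remark: the hand of the catalyst in step 7 is chosen by trial, not by a model for this tethered substrate; both antipodes are equally available, and the one to use is that which forms C10 with the required configuration.

Step 1
Reactants: 1 3-butyn-1-ol; 2 trimethyl 4-bromoorthobutyrate
Product: 3 8,8,8-trimethoxyoct-3-yn-1-ol
Conditions: LiNH2 (2.2 equiv), liq. NH3/THF, −33 °C; then 2; water, NaHCO3 work-up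
Reagents that add atoms: none
Why: The alkynol dianion should alkylate at the acetylide carbon (far more nucleophilic than the alkoxide) with the primary bromide, the ortho ester being inert to amide base; acetylide SN2 alkylation.

Step 2
Reactants: 3 8,8,8-trimethoxyoct-3-yn-1-ol; 4 N-methoxy-N-methylacetamide
Product: 7 methyl (5E)-6-(2-hydroxyethyl)-5-methyl-7-oxooct-5-enoate, via alkenylmagnesium alkoxide 5 (not isolated), via ortho ester enone 6 (not isolated)
Conditions: MeMgBr (5 equiv), Fe(acac)3 (15 mol%), THF, 0 °C; then 4 (6 equiv), 0 °C to rt; then 0.5 M HCl, THF, 0 °C, brief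
Reagents that add atoms: methylmagnesium bromide, C[Mg]Br; water, O
Why: Alkoxide-directed iron-catalysed syn-carbomagnesiation should place the methyl on the distal alkyne carbon (C10) and magnesium on C9 in a five-membered chelate, so that Weinreb acylation of the alkenyl Grignard gives the tetrasubstituted enone with the C10 methyl cis to the acetyl group (tether trans), and the acid work-up turns the ortho ester into the methyl ester.

Step 3
Reactants: 7 methyl (5E)-6-(2-hydroxyethyl)-5-methyl-7-oxooct-5-enoate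
Product: 8 methyl (5E)-6-(2-iodoethyl)-5-methyl-7-oxooct-5-enoate
Conditions: I2, PPh3, imidazole, CH2Cl2, 0 °C
Reagents that add atoms: iodine, II
Why: Appel-type iodination of the unhindered primary alcohol through its alkoxyphosphonium salt should proceed under neutral conditions that leave the enone geometry and the ester untouched.

Step 4
Reactants: 8 methyl (5E)-6-(2-iodoethyl)-5-methyl-7-oxooct-5-enoate; 9 chloroprene (2-chlorobuta-1,3-diene)
Product: 11 methyl (5E)-5-methyl-6-(3-methylidenepent-4-en-1-yl)-7-oxooct-5-enoate, via alkylzinc iodide 10 (not isolated)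
Conditions: Zn dust, LiCl, THF, 35 °C; then 9 (3 equiv), Pd(OAc)2 (2 mol%), SPhos (4 mol%), THF, rt
Reagents that add atoms: none
Why: Zinc insertion gives an alkylzinc iodide that tolerates ketone and ester, and Negishi cross-coupling with the alkenyl chloride should deliver the 2-substituted buta-1,3-diene (C13–C16) directly.

Step 5
Reactants: 11 methyl (5E)-5-methyl-6-(3-methylidenepent-4-en-1-yl)-7-oxooct-5-enoate
Product: 12 methyl (5E)-5-methyl-6-(3-methylidenepent-4-en-1-yl)-7-[(triisopropylsilyl)oxy]octa-5,7-dienoate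
Conditions: TIPSOTf (1.3 equiv), Et3N (2 equiv), CH2Cl2, −20 to 0 °C
Reagents that add atoms: triisopropylsilyl triflate, CC(C)[Si](C(C)C)(C(C)C)OS(=O)(=O)C(F)(F)F
Why: Soft enolisation of the methyl ketone (its only α-hydrogens are on C7) should give the kinetic cross-conjugated 2-silyloxy diene, while the far less acidic ester is not silylated; silyl enol ether formation.

Step 6
Reactants: 12 methyl (5E)-5-methyl-6-(3-methylidenepent-4-en-1-yl)-7-[(triisopropylsilyl)oxy]octa-5,7-dienoate
Product: 14 (7E)-7-methyl-8-(3-methylidenepent-4-en-1-yl)-9-[(triisopropylsilyl)oxy]deca-1,7,9-trien-3-one, via Weinreb amide 13 (not isolated)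
Conditions: MeNHOMe·HCl (1.5 equiv), i-PrMgCl (3 equiv), THF, −20 °C; then CH2=CHMgBr (3 equiv), −20 to 0 °C; inverse quench into cold aq. NH4Cl; used at once
Reagents that add atoms: vinylmagnesium bromide, C=C[Mg]Br
Why: The magnesium amide converts the methyl ester into the Weinreb amide, whose chelated tetrahedral adduct with the vinyl Grignard reagent should release the vinyl ketone only on quench, the silyl dienol ether being stable to both reagents; Weinreb ketone synthesis.

Step 7
Reactants: 14 (7E)-7-methyl-8-(3-methylidenepent-4-en-1-yl)-9-[(triisopropylsilyl)oxy]deca-1,7,9-trien-3-one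
Product: 16 (4aR,8aS)-4a-methyl-5-(3-methylidenepent-4-en-1-yl)-6-[(triisopropylsilyl)oxy]-3,4,4a,7,8,8a-hexahydronaphthalen-1(2H)-one, via cis-fused adduct 15 (not isolated)
Conditions: 3,3′-bis(2,4,6-triisopropylphenyl)-1,1′-binaphthalene-2,2′-diyl N-triflylphosphoramide (10 mol% of the antipode that gives 15), toluene, 0.01 M, −78 to −40 °C; Et3N quench; then DBU (0.3 equiv), CH2Cl2, rt
Reagents that add atoms: none
Why: The chiral acid hydrogen-bonds to the C4 carbonyl and, within this ion pair, the 2-silyloxy diene adds to the vinyl ketone in a concerted but asynchronous [4+2] in which C7–C6 bonding runs ahead of C10–C5 bonding; the closest known reaction type is the chiral Brønsted acid-catalysed Diels–Alder reaction of 2-silyloxy dienes with alkyl vinyl ketones, run here as a type 1 intramolecular Diels–Alder reaction of a 1,7,9-decatrien-3-one. Ring B is closed by the cycloaddition itself and ring A by the C1–C3 tether, fused across the new C5–C10 bond. The polarity is matched (nucleophilic C7 onto the β-carbon C6, the substituted diene terminus C10 onto the carbonyl-bearing C5), and the (E)-geometry of C9=C10 keeps the tether outside the diene so that the s-cis form can be reached. C10, the only new stereocentre that cannot be corrected afterwards, is set by the catalyst, which differentiates the two faces of the diene terminus presented to the bound enone. C5 should form mainly in the endo mode (cis-fused 15) but lies α to the C4 ketone, so DBU equilibrates it to the trans-fused ketone with H5 anti to the axial C10 methyl. The step needs enantiofacial control and a slow uncatalysed background reaction, which low temperature, high dilution and binding of the acid to the only basic carbonyl group should secure.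

Step 8
Reactants: 16 (4aR,8aS)-4a-methyl-5-(3-methylidenepent-4-en-1-yl)-6-[(triisopropylsilyl)oxy]-3,4,4a,7,8,8a-hexahydronaphthalen-1(2H)-one
Product: 17 (1R,4aR,8aS)-4a-methyl-5-(3-methylidenepent-4-en-1-yl)-6-[(triisopropylsilyl)oxy]-3,4,4a,7,8,8a-hexahydro-2H-spiro[naphthalene-1,2′-oxirane]
Conditions: Me3SI (3 equiv), KN(SiMe3)2 (2.8 equiv), THF, −10 °C; then 16, −10 °C to rt
Reagents that add atoms: trimethylsulfonium iodide, C[S+](C)C.[I-]
Why: Corey–Chaykovsky epoxidation, in which the ylide should attack C4 from the equatorial side because the axial trajectory is blocked by the syn-axial C10 methyl, so the new CH2 is equatorial and the epoxide oxygen axial (cis to the C10 methyl).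

Step 9
Reactants: 17 (1R,4aR,8aS)-4a-methyl-5-(3-methylidenepent-4-en-1-yl)-6-[(triisopropylsilyl)oxy]-3,4,4a,7,8,8a-hexahydro-2H-spiro[naphthalene-1,2′-oxirane]
Product: 18 [(1R,4aR,8aS)-1,4a-dimethyl-5-(3-methylidenepent-4-en-1-yl)-6-[(triisopropylsilyl)oxy]-1,2,3,4,4a,7,8,8a-octahydronaphthalen-1-yl]methanol
Conditions: Me3Al (5 equiv), hexane/CH2Cl2, −78 to 0 °C; aq. KNaC4H4O6 work-up
Reagents that add atoms: trimethylaluminium, C[Al](C)C
Why: Lewis acid-activated methylative opening of the 2,2-disubstituted epoxide at its tertiary carbon should deliver methyl to C4 anti to the axial C–O bond (the face away from the C10 methyl), so C18 ends up equatorial and the C19 hydroxymethyl axial, cis to the C10 methyl; Me3Al epoxide opening with inversion.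

Step 10
Reactants: 18 [(1R,4aR,8aS)-1,4a-dimethyl-5-(3-methylidenepent-4-en-1-yl)-6-[(triisopropylsilyl)oxy]-1,2,3,4,4a,7,8,8a-octahydronaphthalen-1-yl]methanol
Product: 19 (1S,4aS,5R,8aR)-5-(hydroxymethyl)-5,8a-dimethyl-1-(3-methylidenepent-4-en-1-yl)octahydronaphthalen-2(1H)-one
Conditions: Bu4NF (1.3 equiv), THF, 0 °C to rt
Reagents that add atoms: none
Why: Fluoride cleavage of the silyl enol ether gives the C8 enolate, whose protonation is reversible under the mildly basic conditions, so C9 should settle with the side chain equatorial (H9 axial, anti to the C10 methyl); desilylation with thermodynamic control.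

Step 11
Reactants: 19 (1S,4aS,5R,8aR)-5-(hydroxymethyl)-5,8a-dimethyl-1-(3-methylidenepent-4-en-1-yl)octahydronaphthalen-2(1H)-one
Product: 20 [(1R,4aS,5R,8aS)-1,4a-dimethyl-6-methylidene-5-(3-methylidenepent-4-en-1-yl)decahydronaphthalen-1-yl]methanol
Conditions: Ph3PCH3Br (4 equiv), KOtBu (3.8 equiv), THF, 0 °C to reflux
Reagents that add atoms: methyltriphenylphosphonium bromide, C[P+](c1ccccc1)(c1ccccc1)c1ccccc1.[Br-]
Why: Wittig methylenation of the C8 ketone, with excess ylide covering the free hydroxyl, should install C17, and any C9 epimerisation under the basic conditions returns the equatorial isomer.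

Step 12
Reactants: 20 [(1R,4aS,5R,8aS)-1,4a-dimethyl-6-methylidene-5-(3-methylidenepent-4-en-1-yl)decahydronaphthalen-1-yl]methanol; 21 2-[bis(2,2,2-trifluoroethoxy)phosphoryl]acetic acid
Product: 22 [(1R,4aS,5R,8aS)-1,4a-dimethyl-6-methylidene-5-(3-methylidenepent-4-en-1-yl)decahydronaphthalen-1-yl]methyl 2-[bis(2,2,2-trifluoroethoxy)phosphoryl]acetate
Conditions: EDC·HCl (1.5 equiv), DMAP (0.2 equiv), CH2Cl2, 0 °C to rt
Reagents that add atoms: none
Why: Steglich esterification should acylate the hindered neopentyl C19 alcohol with the small, unbranched phosphonoacetic acid without touching the alkenes.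

Step 13
Reactants: 22 [(1R,4aS,5R,8aS)-1,4a-dimethyl-6-methylidene-5-(3-methylidenepent-4-en-1-yl)decahydronaphthalen-1-yl]methyl 2-[bis(2,2,2-trifluoroethoxy)phosphoryl]acetate; 23 4-[(tert-butyldimethylsilyl)oxy]benzaldehyde
Product: 25 [(1R,4aS,5R,8aS)-1,4a-dimethyl-6-methylidene-5-(3-methylidenepent-4-en-1-yl)decahydronaphthalen-1-yl]methyl (2Z)-3-(4-hydroxyphenyl)prop-2-enoate, via silyl-protected Z ester 24 (not isolated)
Conditions: KN(SiMe3)2, 18-crown-6, THF, −78 °C; then 23; then AcOH (3 equiv), Bu4NF (1.5 equiv), −78 to 0 °C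
Reagents that add atoms: none
Why: Still–Gennari olefination with the trifluoroethyl phosphonate should give the Z-cinnamate under kinetic control (fast elimination from the first-formed adduct), and buffered fluoride then frees the phenol without generating a phenoxide that could isomerise the Z double bond.

Compound list
1 | 3-butyn-1-ol | C#CCCO | starting material
2 | trimethyl 4-bromoorthobutyrate (4-bromo-1,1,1-trimethoxybutane) | COC(OC)(OC)CCCBr | starting material
3 | 8,8,8-trimethoxyoct-3-yn-1-ol | OCCC#CCCCC(OC)(OC)OC | intermediate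
4 | N-methoxy-N-methylacetamide | CC(=O)N(C)OC | starting material
5 | bromomagnesium (3E)-3-(bromomagnesio)-8,8,8-trimethoxy-4-methyloct-3-en-1-olate (alkenylmagnesium alkoxide) | COC(OC)(OC)CCC/C(C)=C(/[Mg]Br)CCO[Mg]Br | intermediate
6 | (3E)-3-(2-hydroxyethyl)-8,8,8-trimethoxy-4-methyloct-3-en-2-one (ortho ester enone) | CC(=O)/C(CCO)=C(\C)CCCC(OC)(OC)OC | intermediate
7 | methyl (5E)-6-(2-hydroxyethyl)-5-methyl-7-oxooct-5-enoate | CC(=O)/C(CCO)=C(\C)CCCC(=O)OC | intermediate
8 | methyl (5E)-6-(2-iodoethyl)-5-methyl-7-oxooct-5-enoate | CC(=O)/C(CCI)=C(\C)CCCC(=O)OC | intermediate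
9 | chloroprene (2-chlorobuta-1,3-diene) | C=CC(Cl)=C | starting material
10 | [(3E)-3-acetyl-8-methoxy-4-methyl-8-oxooct-3-en-1-yl]zinc iodide (alkylzinc iodide) | CC(=O)/C(CC[Zn]I)=C(\C)CCCC(=O)OC | intermediate
11 | methyl (5E)-5-methyl-6-(3-methylidenepent-4-en-1-yl)-7-oxooct-5-enoate | CC(=O)/C(CCC(=C)C=C)=C(\C)CCCC(=O)OC | intermediate
12 | methyl (5E)-5-methyl-6-(3-methylidenepent-4-en-1-yl)-7-[(triisopropylsilyl)oxy]octa-5,7-dienoate | C=C(O[Si](C(C)C)(C(C)C)C(C)C)/C(CCC(=C)C=C)=C(\C)CCCC(=O)OC | intermediate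
13 | (5E)-N-methoxy-N,5-dimethyl-6-(3-methylidenepent-4-en-1-yl)-7-[(triisopropylsilyl)oxy]octa-5,7-dienamide (Weinreb amide) | C=C(O[Si](C(C)C)(C(C)C)C(C)C)/C(CCC(=C)C=C)=C(\C)CCCC(=O)N(C)OC | intermediate
14 | (7E)-7-methyl-8-(3-methylidenepent-4-en-1-yl)-9-[(triisopropylsilyl)oxy]deca-1,7,9-trien-3-one | C=CC(=O)CCC/C(C)=C(\CCC(=C)C=C)C(=C)O[Si](C(C)C)(C(C)C)C(C)C | intermediate
15 | (4aR,8aR)-4a-methyl-5-(3-methylidenepent-4-en-1-yl)-6-[(triisopropylsilyl)oxy]-3,4,4a,7,8,8a-hexahydronaphthalen-1(2H)-one (cis-fused adduct) | C=CC(=C)CCC1=C(O[Si](C(C)C)(C(C)C)C(C)C)CC[C@H]2C(=O)CCC[C@@]12C | intermediate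
16 | (4aR,8aS)-4a-methyl-5-(3-methylidenepent-4-en-1-yl)-6-[(triisopropylsilyl)oxy]-3,4,4a,7,8,8a-hexahydronaphthalen-1(2H)-one (trans-fused) | C=CC(=C)CCC1=C(O[Si](C(C)C)(C(C)C)C(C)C)CC[C@@H]2C(=O)CCC[C@@]12C | intermediate
17 | (1R,4aR,8aS)-4a-methyl-5-(3-methylidenepent-4-en-1-yl)-6-[(triisopropylsilyl)oxy]-3,4,4a,7,8,8a-hexahydro-2H-spiro[naphthalene-1,2′-oxirane] (epoxide oxygen axial, cis to the angular methyl) | C=CC(=C)CCC1=C(O[Si](C(C)C)(C(C)C)C(C)C)CC[C@@H]2[C@]3(OC3)CCC[C@@]12C | intermediate
18 | [(1R,4aR,8aS)-1,4a-dimethyl-5-(3-methylidenepent-4-en-1-yl)-6-[(triisopropylsilyl)oxy]-1,2,3,4,4a,7,8,8a-octahydronaphthalen-1-yl]methanol | C=CC(=C)CCC1=C(O[Si](C(C)C)(C(C)C)C(C)C)CC[C@@H]2[C@](C)(CO)CCC[C@@]12C | intermediate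
19 | (1S,4aS,5R,8aR)-5-(hydroxymethyl)-5,8a-dimethyl-1-(3-methylidenepent-4-en-1-yl)octahydronaphthalen-2(1H)-one | C=CC(=C)CC[C@@H]1C(=O)CC[C@@H]2[C@](C)(CO)CCC[C@@]12C | intermediate
20 | [(1R,4aS,5R,8aS)-1,4a-dimethyl-6-methylidene-5-(3-methylidenepent-4-en-1-yl)decahydronaphthalen-1-yl]methanol (ent-labda-8(17),13(16),14-trien-19-ol) | C=CC(=C)CC[C@@H]1C(=C)CC[C@@H]2[C@](C)(CO)CCC[C@@]12C | intermediate
21 | 2-[bis(2,2,2-trifluoroethoxy)phosphoryl]acetic acid | OC(=O)CP(=O)(OCC(F)(F)F)OCC(F)(F)F | starting material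
22 | [(1R,4aS,5R,8aS)-1,4a-dimethyl-6-methylidene-5-(3-methylidenepent-4-en-1-yl)decahydronaphthalen-1-yl]methyl 2-[bis(2,2,2-trifluoroethoxy)phosphoryl]acetate | C=CC(=C)CC[C@@H]1C(=C)CC[C@@H]2[C@](C)(COC(=O)CP(=O)(OCC(F)(F)F)OCC(F)(F)F)CCC[C@@]12C | intermediate
23 | 4-[(tert-butyldimethylsilyl)oxy]benzaldehyde | O=Cc1ccc(O[Si](C)(C)C(C)(C)C)cc1 | starting material
24 | [(1R,4aS,5R,8aS)-1,4a-dimethyl-6-methylidene-5-(3-methylidenepent-4-en-1-yl)decahydronaphthalen-1-yl]methyl (2Z)-3-{4-[(tert-butyldimethylsilyl)oxy]phenyl}prop-2-enoate | C=CC(=C)CC[C@@H]1C(=C)CC[C@@H]2[C@](C)(COC(=O)/C=C\c3ccc(O[Si](C)(C)C(C)(C)C)cc3)CCC[C@@]12C | intermediate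
25 | [(1R,4aS,5R,8aS)-1,4a-dimethyl-6-methylidene-5-(3-methylidenepent-4-en-1-yl)decahydronaphthalen-1-yl]methyl (2Z)-3-(4-hydroxyphenyl)prop-2-enoate (CNP0131099.2) | C=CC(=C)CC[C@@H]1C(=C)CC[C@@H]2[C@](C)(COC(=O)/C=C\c3ccc(O)cc3)CCC[C@@]12C | target

Total step count: 13. Longest linear sequence: 13 steps (from 1 to 25).

Steps most likely to fail

Step 7. The chiral acid may discriminate the two faces of the diene terminus poorly in this tethered transition state, or an uncatalysed cyclisation may erode the enantiomeric purity at C10; the endo-to-trans equilibration at C5 may also stop at a mixture. The fallback replaces catalytic induction by a classical resolution. It sets out from trienone 14, which is cyclised without a chiral catalyst (toluene, 60 °C, then DBU) to the racemic trans-fused ketone F1. Lithiated (S)-N,S-dimethyl-S-phenylsulfoximine (THF, −78 °C) adds to the C4 carbonyl to give two diastereomeric adducts that are separated on silica. The diastereomer of the (4aR,8aS) series, β-hydroxysulfoximine F2, is heated in toluene at 110 °C, which expels the sulfoximine and comes back to the route at ketone 16.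

Step 9. The aluminium-bound epoxide may ionise and then undergo hydride shift to an aldehyde or proton loss to an allylic alcohol faster than methyl transfer, or methyl may be delivered without facial fidelity at C4. The fallback builds the quaternary centre by nitrile alkylation and sets out from ketone 16. Reductive cyanation with TosMIC and KOtBu (DME/t-BuOH) should give the C4 nitrile F3 as an epimer mixture. Deprotonation with LiN(iPr)2 and methylation with MeI, the electrophile entering anti to the C10 methyl, should give the axial nitrile F4. Reduction with i-Bu2AlH (toluene, −78 °C) and hydrolysis gives the aldehyde F5, and NaBH4 in MeOH comes back to the route at alcohol 18.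

Step 2. Acyl transfer to the hindered, chelated alkenylmagnesium may be slow while the excess MeMgBr consumes the amide, so that the protonated trisubstituted alkene results. The fallback forms the C8–C9 bond by cross-coupling and sets out from alkyne 3. The same carbomagnesiation mixture is quenched with I2 to give the alkenyl iodide F6. Stille coupling with tributyl(1-ethoxyvinyl)stannane (Pd(PPh3)4, CuI, DMF) gives the dienyl enol ether F7. Treatment with 0.5 M HCl in THF hydrolyses the enol ether and the ortho ester together and comes back to the route at hydroxy enone 7.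

Further compounds
F1 | step 7 | racemic trans-fused 4a-methyl-5-(3-methylidenepent-4-en-1-yl)-6-[(triisopropylsilyl)oxy]-3,4,4a,7,8,8a-hexahydronaphthalen-1(2H)-one (both enantiomers) | C=CC(=C)CCC1=C(O[Si](C(C)C)(C(C)C)C(C)C)CC[C@@H]2C(=O)CCC[C@@]12C.C=CC(=C)CCC1=C(O[Si](C(C)C)(C(C)C)C(C)C)CC[C@H]2C(=O)CCC[C@]12C
F2 | step 7 | (1R,4aR,8aS)-4a-methyl-5-(3-methylidenepent-4-en-1-yl)-1-{[(S)-N-methyl-S-phenylsulfonimidoyl]methyl}-6-[(triisopropylsilyl)oxy]-1,2,3,4,4a,7,8,8a-octahydronaphthalen-1-ol | C=CC(=C)CCC1=C(O[Si](C(C)C)(C(C)C)C(C)C)CC[C@@H]2[C@](C[S@@](=O)(=NC)c3ccccc3)(O)CCC[C@@]12C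
F3 | step 9 | (4aR,8aR)-4a-methyl-5-(3-methylidenepent-4-en-1-yl)-6-[(triisopropylsilyl)oxy]-1,2,3,4,4a,7,8,8a-octahydronaphthalene-1-carbonitrile (C1 epimers) | C=CC(=C)CCC1=C(O[Si](C(C)C)(C(C)C)C(C)C)CC[C@@H]2C(C#N)CCC[C@@]12C
F4 | step 9 | (1R,4aR,8aS)-1,4a-dimethyl-5-(3-methylidenepent-4-en-1-yl)-6-[(triisopropylsilyl)oxy]-1,2,3,4,4a,7,8,8a-octahydronaphthalene-1-carbonitrile | C=CC(=C)CCC1=C(O[Si](C(C)C)(C(C)C)C(C)C)CC[C@@H]2[C@](C)(C#N)CCC[C@@]12C
F5 | step 9 | (1R,4aR,8aS)-1,4a-dimethyl-5-(3-methylidenepent-4-en-1-yl)-6-[(triisopropylsilyl)oxy]-1,2,3,4,4a,7,8,8a-octahydronaphthalene-1-carbaldehyde | C=CC(=C)CCC1=C(O[Si](C(C)C)(C(C)C)C(C)C)CC[C@@H]2[C@](C)(C=O)CCC[C@@]12C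
F6 | step 2 | (3E)-3-iodo-8,8,8-trimethoxy-4-methyloct-3-en-1-ol | COC(OC)(OC)CCC/C(C)=C(/I)CCO
F7 | step 2 | (3E)-3-(1-ethoxyethenyl)-8,8,8-trimethoxy-4-methyloct-3-en-1-ol | COC(OC)(OC)CCC/C(C)=C(/C(=C)OCC)CCO
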